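**Str, strategy.** Everything rests on cutting the C2–C3 bond (and C2=C3 alkene) of the cyclohexenone ring (longipinane numbering): what remains, the cyclobutane C4–C5–C11–C10 bridged by the C6–C9 chain, has a mirror plane through C5, C10 and that chain which exchanges C4 and C11. The key step lets a chiral primary amine condense the enantiotopic acetyl groups on C4 and C11, closing the enone ring and fixing C4, C5, C10 and C11 in one operation. Its precursor is the meso 4,11-diacetyl bicyclo[4.1.1]octane whose C7 and C9 carbonyls carry two different achiral ketals (dioxolane, dimethyl ketal), so that O7 and O9 can later be unmasked and esterified one after the other.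

Key step: step 14

Remarks on the chemistry (before the steps)
- Atom labels C1–C11 are those of the target skeleton and are used for all intermediates: six-membered ring C1–C2–C3–C4–C10–C11, seven-membered ring C4–C5–C6–C7–C8–C9–C10, extra bond C5–C11, methyl groups on C3, C6 (two) and C10. α is the face of the seven-membered ring turned towards C11, β the face turned towards C4. The target is read as the 9α-angelate 7β-tiglate, (4R,5S,7R,9R,10R,11R).
- Compounds 9–11, 13, 15, 16 and 19–22 are racemic and/or diastereomer mixtures; 17, 23 and 24 are achiral; from 26 on the compounds are single enantiomers.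
- Design choices: the ring alkene is placed at C4=C5 so that the carbene of step 9 inserts into the tertiary C10–H bond and no O–C–H bond lies 1,5 to the carbene carbon. The two ketals differ so that C9 and C7 can be addressed by chemical means.
- Assumption: the sense in which the cinchona amine picks one acetyl group cannot be derived from the acyclic precedent. The quinine-derived amine is written; its quinidine-derived pseudoenantiomer is the direct replacement if the opposite sense is found.
- Assumption: 1, 2, 8, 30 and 35 are purchased.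

Step 1
Reactants: 1 2,2-dimethylbut-3-enoic acid; 2 potassium methyl malonate
Product: 4 methyl 4,4-dimethyl-3-oxohex-5-enoate, via acyl imidazolide 3 (not isolated)
Conditions: CDI, THF, rt; then 2, MgCl2, Et3N, 50 °C; aq. HCl
Reagents that add atoms: potassium methyl malonate 2, [K+].[O-]C(=O)CC(=O)OC
Why: Masamune–Brooks β-keto ester synthesis, in which the acyl imidazolide acylates the magnesium enolate of the malonate half-ester and the adduct loses CO2 on acidic work-up, a sequence that tolerates α-quaternary acids.

Step 2
Reactants: 4 methyl 4,4-dimethyl-3-oxohex-5-enoate; 5 ethylene glycol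
Product: 6 methyl 2-[2-(2-methylbut-3-en-2-yl)-1,3-dioxolan-2-yl]acetate
Conditions: 5, TsOH·H2O (cat.), benzene, reflux, Dean–Stark trap
Reagents that add atoms: ethylene glycol 5, OCCO
Why: Acid-catalysed ketalisation with azeotropic removal of water, which for a β-keto ester takes place at the ketone only and here masks the future C7 carbonyl while it is still activated and accessible.

Step 3
Reactants: 6 methyl 2-[2-(2-methylbut-3-en-2-yl)-1,3-dioxolan-2-yl]acetate
Product: 7 2-[2-(2-methylbut-3-en-2-yl)-1,3-dioxolan-2-yl]acetaldehyde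
Conditions: i-Bu2AlH, CH2Cl2, −78 °C; MeOH, aq. KNaC4H4O6
Reagents that add atoms: none
Why: Partial reduction of a methyl ester with i-Bu2AlH at low temperature stops at the aldehyde stage through the chelated aluminium hemiacetal, and ketal and alkene are inert.

Step 4
Reactants: 7 2-[2-(2-methylbut-3-en-2-yl)-1,3-dioxolan-2-yl]acetaldehyde; 8 but-2-enylmagnesium chloride
Product: 9 3-methyl-1-[2-(2-methylbut-3-en-2-yl)-1,3-dioxolan-2-yl]pent-4-en-2-ol (racemic, both diastereomers)
Conditions: 8, THF, −78 °C; aq. NH4Cl
Reagents that add atoms: but-2-enylmagnesium chloride 8, CC=CC[Mg]Cl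
Why: Crotyl Grignard reagents add to aldehydes through their γ-carbon (SE2′), which delivers the C10 methyl and the second vinyl group in one step; the two new centres are formed unselectively, which does no harm because C9 is oxidised in step 6 and C10 ends up on the mirror plane of 17.

Step 5
Reactants: 9 3-methyl-1-[2-(2-methylbut-3-en-2-yl)-1,3-dioxolan-2-yl]pent-4-en-2-ol
Product: 10 8,11,11-trimethyl-1,4-dioxaspiro[4.6]undec-9-en-7-ol (ring C4=C5–C6(Me)2–C7(dioxolane)–C8H2–C9H(OH)–C10H(Me); racemic, both diastereomers)
Conditions: second-generation Grubbs catalyst RuCl2(PCy3)(H2IMes)(=CHPh) (5 mol%), CH2Cl2, 40 °C, high dilution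
Reagents that add atoms: none
Why: Ring-closing metathesis of the 1,8-diene closes the seven-membered ring as its cis alkene with loss of ethylene, the gem-dimethyl group and the spiro-ketal favouring the folded conformer.

Step 6
Reactants: 10 8,11,11-trimethyl-1,4-dioxaspiro[4.6]undec-9-en-7-ol
Product: 11 8,11,11-trimethyl-1,4-dioxaspiro[4.6]undec-9-en-7-one (racemic)
Conditions: Dess–Martin periodinane, NaHCO3, CH2Cl2, 0 °C → rt
Reagents that add atoms: none
Why: Dess–Martin oxidation of the secondary alcohol under buffered, neutral conditions should give the β,γ-unsaturated ketone without moving the alkene into conjugation.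

Step 7
Reactants: 11 8,11,11-trimethyl-1,4-dioxaspiro[4.6]undec-9-en-7-one; 12 methoxytrimethylsilane
Product: 13 7,7-dimethoxy-8,11,11-trimethyl-1,4-dioxaspiro[4.6]undec-9-ene (racemic)
Conditions: 12, Me3SiOTf (cat.), CH2Cl2, −78 °C; pyridine quench
Reagents that add atoms: methoxytrimethylsilane 12, CO[Si](C)(C)C
Why: Noyori-type aprotic ketalisation with a silyl ether and catalytic silyl triflate converts the C9 ketone into its dimethyl ketal at low temperature, conditions under which the dioxolane and the position of the alkene should be kept.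

Step 8
Reactants: 13 7,7-dimethoxy-8,11,11-trimethyl-1,4-dioxaspiro[4.6]undec-9-ene; 14 bromoform
Product: 15 8,8-dibromo-5,5-dimethoxy-2,2,6-trimethylspiro[bicyclo[5.1.0]octane-3,2'-[1,3]dioxolane] (cis-fused; C10 methyl trans to the CBr2 carbon C11; racemic)
Conditions: 14, 50% aq. NaOH, BnEt3NCl (cat.), CH2Cl2, 0 °C → rt
Reagents that add atoms: bromoform 14, BrC(Br)Br
Why: Dibromocarbene made under phase-transfer conditions (Makosza) adds stereospecifically to the cis alkene from the face opposite to the C10 methyl group, which leaves the C10–H bond on the side of the new carbon C11.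

Step 9
Reactants: 15 8,8-dibromo-5,5-dimethoxy-2,2,6-trimethylspiro[bicyclo[5.1.0]octane-3,2'-[1,3]dioxolane]
Product: 17 6,6-dimethoxy-3,3,7-trimethylspiro[tricyclo[5.1.0.0(2,8)]octane-4,2'-[1,3]dioxolane] (achiral bicyclobutane, central bond C4–C11, wing carbons C5 and C10), via lithium bromocarbenoid 16 (not isolated)
Conditions: MeLi, Et2O, −78 → 0 °C
Reagents that add atoms: none
Why: Bromine–lithium exchange and loss of LiBr give the cyclopropylidene, which inserts with retention into the neighbouring tertiary C10–H bond; this is the known 1,3-C–H insertion of bicyclo[n.1.0]alkylidenes to 2,4-bridged bicyclobutanes, here aided by the syn tertiary C–H and by the crowding that disfavours opening to the cyclic allene.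

Step 10
Reactants: 17 the bicyclobutane; 18 acetaldehyde
Product: 20 the 1-(1-hydroxyethyl) derivative of 17 (CH(OH)CH3 on bridgehead C4; racemic, both carbinol epimers), via bridgehead lithium compound 19 (not isolated)
Conditions: n-BuLi, TMEDA, Et2O, 0 °C → rt; then 18, −78 °C
Reagents that add atoms: acetaldehyde 18, CC=O
Why: The bridgehead C–H bonds of a bicyclobutane have enough s-character to be metalated by n-BuLi/TMEDA, and the bridgehead lithium adds to the aldehyde; the two bridgeheads are enantiotopic, so the mono-adduct is racemic.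

Step 11
Reactants: 20 the 1-(1-hydroxyethyl) bicyclobutane; 18 acetaldehyde
Product: 22 the 1,8-bis(1-hydroxyethyl) derivative of 17 (carbinols on C4 and C11; carbinol diastereomers), via dilithio alkoxide 21 (not isolated)
Conditions: n-BuLi (2.2 equiv), TMEDA, Et2O, 0 °C → rt; then 18, −78 °C
Reagents that add atoms: acetaldehyde 18, CC=O
Why: After deprotonation of the hydroxyl group the second bridgehead is metalated in the same way and trapped with acetaldehyde, an aldehyde being used because a bridgehead ketone would not survive the second metalation.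

Step 12
Reactants: 22 the 1,8-bis(1-hydroxyethyl) bicyclobutane
Product: 23 the 1,8-diacetyl derivative of 17 (acetyl groups on C4 and C11; achiral)
Conditions: Dess–Martin periodinane, pyridine, CH2Cl2, 0 °C
Reagents that add atoms: none
Why: Dess–Martin oxidation under basic buffering converts both acid-sensitive bicyclobutyl carbinols into methyl ketones and removes the carbinol stereocentres.

Step 13
Reactants: 23 the 1,8-diacetyl bicyclobutane
Product: 24 meso-7,8-diacetyl-5,5-dimethoxy-2,2,6-trimethylspiro[bicyclo[4.1.1]octane-3,2'-[1,3]dioxolane] (acetyl groups on C4 and C11; drawn as the isomer with both acetyl groups anti to the C6–C9 bridge; formed together with its C4 and C11 epimers and carried on as this mixture)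
Conditions: SmI2, THF, MeOH, −78 °C
Reagents that add atoms: none
Why: Electron transfer to a ketone that is conjugated with a strained σ bond, as in the SmI2 opening of cyclopropyl ketones, should cleave the central C4–C11 bond to a bis-enolate whose protonation gives the cyclobutane-1,3-diyl diketone; protonation comes from the open face, so the needed anti,anti isomer must be reached by the epimerisation built into step 14.

Step 14
Reactants: 24 the meso 4,11-diacetyl diketone
Product: 26 (4R,5S,10R,11R)-9,9-dimethoxylongipin-2-ene-1,7-dione 7-(ethylene ketal), via ketol 25 (not isolated)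
Conditions: 9-amino-9-deoxy-epi-quinine (20 mol%), AcOH (60 mol%), toluene, 40 °C
Reagents that add atoms: none
Why: Proposed new method: the primary amine turns one acetyl group into an enamine whose carbon C2 adds to the carbonyl carbon C3 of the other acetyl group, and ketol 25 then dehydrates irreversibly to the C2=C3 enone; the closest known reaction is the cinchona-amine-catalysed desymmetrising aldol condensation of 4-substituted heptane-2,6-diones to 5-substituted 3-methylcyclohex-2-enones. The new six-membered ring closes in a 6-(enolendo)-exo-trig mode and gives the bicyclo[3.1.1]heptenone part of the cage. C4 and C11 epimerise through enol and enamine forms under the amine/acid conditions, so the epimer mixture from step 13 is funnelled through the single isomer in which both acetyl groups point away from the C6–C9 bridge and can reach each other. C4, C5, C10 and C11 become stereogenic in this one event: their relative configuration is imposed by the cage, their absolute configuration by which of the two enantiotopic acetyl groups the chiral amine converts into the enamine. The selectivity needed is therefore enantiotopic-group selectivity, and because the mirror plane through C5, C10 and the two achiral ketals leaves the substrate without any chirality of its own, nothing in it can bias the catalyst's choice.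

Step 15
Reactants: 26 (4R,5S,10R,11R)-9,9-dimethoxylongipin-2-ene-1,7-dione 7-(ethylene ketal)
Product: 27 (4R,5S,10R,11R)-longipin-2-ene-1,7,9-trione 7-(ethylene ketal)
Conditions: PPTS (cat.), acetone, H2O, rt
Reagents that add atoms: water, O
Why: Acyclic dimethyl ketals are hydrolysed far faster than dioxolanes, so mild aqueous acid should free the C9 ketone alone.

Step 16
Reactants: 27 (4R,5S,10R,11R)-longipin-2-ene-1,7,9-trione 7-(ethylene ketal)
Product: 28 (9R)-1,9-dihydroxylongipin-2-en-7-one ethylene ketal (9α-OH; C1 carbinol configuration not controlled and irrelevant)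
Conditions: (S)-2-methyl-CBS-oxazaborolidine (0.3 equiv), catecholborane (3 equiv), toluene, −78 → −30 °C; MeOH, aq. NaOH
Reagents that add atoms: none
Why: Corey–Bakshi–Shibata reduction, in which the (S)-catalyst tells the quaternary C10 (large) from the C8 methylene (small) and delivers hydride to the β-face of C9 to give the 9R (9α) alcohol, catalyst control being required because the cage offers no facial bias at this remote carbonyl; the C1 enone is reduced too and is restored in step 17.

Step 17
Reactants: 28 (9R)-1,9-dihydroxylongipin-2-en-7-one ethylene ketal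
Product: 29 (4R,5S,9R,10R,11R)-9α-hydroxylongipin-2-ene-1,7-dione 7-(ethylene ketal)
Conditions: MnO2, CH2Cl2, rt
Reagents that add atoms: none
Why: MnO2 oxidises allylic alcohols selectively, so the C1 alcohol returns to the enone while the saturated C9 alcohol stays.

Step 18
Reactants: 29 9α-hydroxylongipin-2-ene-1,7-dione 7-(ethylene ketal); 30 angelic acid
Product: 31 9α-angeloyloxylongipin-2-ene-1,7-dione 7-(ethylene ketal)
Conditions: 30, 2,4,6-Cl3C6H2COCl, Et3N, toluene, rt; then 29, 80 °C
Reagents that add atoms: angelic acid 30, C/C=C(/C)C(=O)O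
Why: Yamaguchi-type mixed-anhydride esterification is the established way to put an angelate on a hindered secondary alcohol without Z to E isomerisation of the acyl group.

Step 19
Reactants: 31 9α-angeloyloxylongipin-2-ene-1,7-dione 7-(ethylene ketal)
Product: 32 (4R,5S,9R,10R,11R)-9α-angeloyloxylongipin-2-ene-1,7-dione
Conditions: TsOH·H2O (cat.), acetone, H2O, 40 °C
Reagents that add atoms: water, O
Why: Acid-catalysed hydrolysis of the remaining dioxolane, helped by the relief of strain next to the quaternary C6, under conditions that an ester, an enone and a β-acyloxy ketone tolerate.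

Step 20
Reactants: 32 9α-angeloyloxylongipin-2-ene-1,7-dione
Product: 33 (7R,9R)-9-angeloyloxy-1,7-dihydroxylongipin-2-ene (7β-OH; C1 carbinol configuration not controlled and irrelevant)
Conditions: (S)-2-methyl-CBS-oxazaborolidine (0.3 equiv), catecholborane (3 equiv), toluene, −78 → −30 °C; MeOH, aq. NaHCO3
Reagents that add atoms: none
Why: Corey–Bakshi–Shibata reduction with the same catalyst, which now reads C6 (quaternary) as large and C8 as small and adds hydride to the α-face of C7 to give the 7R (7β) alcohol trans to the C9 ester; the medium is not basic, so the β-acyloxy ketone should not eliminate, and the C1 ketone is again over-reduced.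

Step 21
Reactants: 33 9-angeloyloxy-1,7-dihydroxylongipin-2-ene
Product: 34 (4R,5S,7R,9R,10R,11R)-9α-angeloyloxy-7β-hydroxylongipin-2-en-1-one
Conditions: MnO2, CH2Cl2, rt
Reagents that add atoms: none
Why: Chemoselective MnO2 oxidation of the allylic C1 alcohol regenerates the enone and leaves the C7 alcohol and the ester.

Step 22
Reactants: 34 9α-angeloyloxy-7β-hydroxylongipin-2-en-1-one; 35 tigloyl chloride
Product: 36 CNP0236543.2, (4R,5S,7R,9R,10R,11R)-9α-angeloyloxy-7β-tigloyloxylongipin-2-en-1-one
Conditions: 35, pyridine, DMAP (cat.), CH2Cl2, 0 °C → rt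
Reagents that add atoms: tigloyl chloride 35, C/C=C(\C)C(Cl)=O
Why: DMAP-catalysed acylation of the hindered secondary alcohol with the acid chloride; the tigloyl group is the stable E isomer and the conditions should leave the angelate untouched.

Compound list
1 | 2,2-dimethylbut-3-enoic acid | C=CC(C)(C)C(=O)O | starting material
2 | potassium methyl malonate | [K+].[O-]C(=O)CC(=O)OC | starting material
3 | 1-(2,2-dimethylbut-3-enoyl)imidazole | C=CC(C)(C)C(=O)n1ccnc1 | intermediate
4 | methyl 4,4-dimethyl-3-oxohex-5-enoate | C=CC(C)(C)C(=O)CC(=O)OC | intermediate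
5 | ethylene glycol | OCCO | starting material
6 | methyl 2-[2-(2-methylbut-3-en-2-yl)-1,3-dioxolan-2-yl]acetate | C=CC(C)(C)C1(CC(=O)OC)OCCO1 | intermediate
7 | 2-[2-(2-methylbut-3-en-2-yl)-1,3-dioxolan-2-yl]acetaldehyde | C=CC(C)(C)C1(CC=O)OCCO1 | intermediate
8 | but-2-enylmagnesium chloride | CC=CC[Mg]Cl | starting material
9 | 3-methyl-1-[2-(2-methylbut-3-en-2-yl)-1,3-dioxolan-2-yl]pent-4-en-2-ol (racemic, both diastereomers) | C=CC(C)(C)C1(CC(O)C(C)C=C)OCCO1 | intermediate
10 | 8,11,11-trimethyl-1,4-dioxaspiro[4.6]undec-9-en-7-ol (racemic, both diastereomers) | CC1C=CC(C)(C)C2(CC1O)OCCO2 | intermediate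
11 | 8,11,11-trimethyl-1,4-dioxaspiro[4.6]undec-9-en-7-one (racemic) | CC1C=CC(C)(C)C2(CC1=O)OCCO2 | intermediate
12 | methoxytrimethylsilane | CO[Si](C)(C)C | starting material
13 | 7,7-dimethoxy-8,11,11-trimethyl-1,4-dioxaspiro[4.6]undec-9-ene (racemic) | CC1C=CC(C)(C)C2(CC1(OC)OC)OCCO2 | intermediate
14 | bromoform | BrC(Br)Br | starting material
15 | 8,8-dibromo-5,5-dimethoxy-2,2,6-trimethylspiro[bicyclo[5.1.0]octane-3,2'-[1,3]dioxolane], cis-fused, 6-methyl trans to the CBr2 carbon (racemic, one enantiomer drawn) | C[C@@H]1[C@@H]2[C@@H](C2(Br)Br)C(C)(C)C3(OCCO3)CC1(OC)OC | intermediate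
16 | 8-bromo-8-lithio carbenoid derived from 15 | C[C@@H]1[C@@H]2[C@@H](C2([Li])Br)C(C)(C)C3(OCCO3)CC1(OC)OC | intermediate
17 | 6,6-dimethoxy-3,3,7-trimethylspiro[tricyclo[5.1.0.0(2,8)]octane-4,2'-[1,3]dioxolane] (achiral bicyclobutane) | C[C@@]12[C@@H]3[C@@H]([C@H]13)C(C)(C)C4(OCCO4)CC2(OC)OC | intermediate
18 | acetaldehyde | CC=O | starting material
19 | bridgehead (C4) lithium derivative of 17 | C[C@@]12[C@]3([Li])[C@@H]([C@H]13)C(C)(C)C4(OCCO4)CC2(OC)OC | intermediate
20 | 17 bearing CH(OH)CH3 on bridgehead C4 (racemic, both carbinol epimers) | C[C@@]12[C@]3(C(C)O)[C@@H]([C@H]13)C(C)(C)C4(OCCO4)CC2(OC)OC | intermediate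
21 | lithium alkoxide of 20, lithiated at bridgehead C11 | C[C@@]12[C@]3(C(C)O[Li])[C@@H]([C@]13[Li])C(C)(C)C4(OCCO4)CC2(OC)OC | intermediate
22 | 17 bearing CH(OH)CH3 on both bridgeheads C4 and C11 (carbinol diastereomers) | C[C@@]12[C@]3(C(C)O)[C@@H]([C@]13C(C)O)C(C)(C)C4(OCCO4)CC2(OC)OC | intermediate
23 | 17 bearing acetyl on both bridgeheads C4 and C11 (achiral) | C[C@@]12[C@]3(C(C)=O)[C@@H]([C@]13C(C)=O)C(C)(C)C4(OCCO4)CC2(OC)OC | intermediate
24 | meso-7,8-diacetyl-5,5-dimethoxy-2,2,6-trimethylspiro[bicyclo[4.1.1]octane-3,2'-[1,3]dioxolane], both acetyl groups anti to the four-carbon bridge (used together with its C4/C11 epimers) | CC(=O)[C@H]1[C@]2(C)C(OC)(OC)CC3(OCCO3)C(C)(C)[C@H]1[C@@H]2C(C)=O | intermediate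
25 | ketol: 3-hydroxy-9,9-dimethoxylongipinane-1,7-dione 7-(ethylene ketal) (C3 carbinol configuration open) | COC1(OC)CC2(OCCO2)C(C)(C)[C@@H]3[C@H]4C(=O)CC(C)(O)[C@@H]3[C@]41C | intermediate
26 | (4R,5S,10R,11R)-9,9-dimethoxylongipin-2-ene-1,7-dione 7-(ethylene ketal) | COC1(OC)CC2(OCCO2)C(C)(C)[C@@H]3[C@H]4C(=O)C=C(C)[C@@H]3[C@]41C | intermediate
27 | (4R,5S,10R,11R)-longipin-2-ene-1,7,9-trione 7-(ethylene ketal) | O=C1CC2(OCCO2)C(C)(C)[C@@H]3[C@H]4C(=O)C=C(C)[C@@H]3[C@]41C | intermediate
28 | (9R)-1,9-dihydroxylongipin-2-en-7-one ethylene ketal (C1 epimers) | O[C@@H]1CC2(OCCO2)C(C)(C)[C@@H]3[C@H]4C(O)C=C(C)[C@@H]3[C@]41C | intermediate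
29 | (4R,5S,9R,10R,11R)-9α-hydroxylongipin-2-ene-1,7-dione 7-(ethylene ketal) | O[C@@H]1CC2(OCCO2)C(C)(C)[C@@H]3[C@H]4C(=O)C=C(C)[C@@H]3[C@]41C | intermediate
30 | angelic acid, (Z)-2-methylbut-2-enoic acid | C/C=C(/C)C(=O)O | starting material
31 | 9α-angeloyloxylongipin-2-ene-1,7-dione 7-(ethylene ketal) | C/C=C(/C)C(=O)O[C@@H]1CC2(OCCO2)C(C)(C)[C@@H]3[C@H]4C(=O)C=C(C)[C@@H]3[C@]41C | intermediate
32 | (4R,5S,9R,10R,11R)-9α-angeloyloxylongipin-2-ene-1,7-dione | C/C=C(/C)C(=O)O[C@@H]1CC(=O)C(C)(C)[C@@H]2[C@H]3C(=O)C=C(C)[C@@H]2[C@]31C | intermediate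
33 | (7R,9R)-9-angeloyloxy-1,7-dihydroxylongipin-2-ene (C1 epimers) | C/C=C(/C)C(=O)O[C@@H]1C[C@@H](O)C(C)(C)[C@@H]2[C@H]3C(O)C=C(C)[C@@H]2[C@]31C | intermediate
34 | (4R,5S,7R,9R,10R,11R)-9α-angeloyloxy-7β-hydroxylongipin-2-en-1-one | C/C=C(/C)C(=O)O[C@@H]1C[C@@H](O)C(C)(C)[C@@H]2[C@H]3C(=O)C=C(C)[C@@H]2[C@]31C | intermediate
35 | tigloyl chloride, (E)-2-methylbut-2-enoyl chloride | C/C=C(\C)C(Cl)=O | starting material
36 | CNP0236543.2, (4R,5S,7R,9R,10R,11R)-9α-angeloyloxy-7β-tigloyloxylongipin-2-en-1-one | C/C=C(/C)C(=O)O[C@@H]1C[C@@H](OC(=O)/C(C)=C/C)C(C)(C)[C@@H]2[C@H]3C(=O)C=C(C)[C@@H]2[C@]31C | target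

Total step count: 22
Longest linear sequence: 22 steps (the route is fully linear from 1)

Steps most likely to fail

1. Step 14 (proposed new method). Possible failures are: epimerisation at C4 and C11 too slow to feed the reactive isomer; weak discrimination between the two acetyl groups on the rigid cyclobutane; retro-aldol outrunning dehydration in the strained ketol; loss of the dimethyl ketal under the acid co-catalyst. Fallback with known chemistry, setting out from 24 and returning at 29: KOH in MeOH brings about epimerisation and aldol condensation without asymmetric induction, through ketol 25 and its mirror-image ketol F1, and should give enone 26 together with its enantiomer, the ent-enone F2. Hydrolysis as in step 15 gives 27 and the ent-trione ketal F3. The (S)-oxazaborolidine reduction of step 16 sets C9 as R on both cage enantiomers and so turns the pair into diastereomers, 28 and the diol F4. MnO2 as in step 17 gives 29 and its diastereomer, the hydroxy enone F5, which are separated by chromatography. 29 continues at step 18.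

2. Step 9. Possible failures are: opening of the cyclopropylidene to the strained cyclic allene followed by dimerisation; transannular insertion into a C8–H bond; a share of the minor cyclopropane diastereomer that has no C10–H bond next to the carbene. Fallback that replaces carbene insertion by carbene addition, setting out from 11 and returning at 17: the thermodynamic enolate of 11 (KN(SiMe3)2, THF) is trapped with formaldehyde at C10 to give the hydroxymethyl ketone F6. Ketalisation as in step 7 (then K2CO3, MeOH) gives the dimethyl ketal alcohol F7, and Dess–Martin oxidation gives the aldehyde F8, which sits on a now quaternary C10. TsNHNH2 gives the tosylhydrazone F9. Heating its sodium salt (NaH, diglyme; aprotic Bamford–Stevens reaction) gives the diazoalkane F10, whose carbene has no hydrogen on the neighbouring carbon to shift and adds across the adjacent C4=C5 bond to give bicyclobutane 17.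

3. Step 20. Possible failures are: slow or poorly face-selective reduction of the very hindered C7 ketone; β-elimination of the C9 ester; erosion of the angelate geometry in steps 19–20. Fallback that uses a hydroxyl-directed reduction, setting out from 29 and returning at 34: hydrolysis of the dioxolane of 29 (TsOH·H2O, acetone, H2O) gives the β-hydroxy ketone F11. Me4NBH(OAc)3 in MeCN/AcOH (Evans–Saksena reduction) delivers hydride from the side of the C9 hydroxyl, leaves the enone alone and gives the trans diol F12. Angeloylation under the conditions of step 18 at the less hindered C9 hydroxyl (next to the tied-back cyclobutane carbon rather than the gem-dimethyl carbon) gives 34, which continues at step 22.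

Further compounds
F1 | step 14 | mirror-image ketol (enantiomer of 25) | COC1(OC)CC2(OCCO2)C(C)(C)[C@H]3[C@@H]4C(=O)CC(C)(O)[C@H]3[C@@]41C
F2 | step 14 | ent-enone, (4S,5R,10S,11S)-9,9-dimethoxylongipin-2-ene-1,7-dione 7-(ethylene ketal) | COC1(OC)CC2(OCCO2)C(C)(C)[C@H]3[C@@H]4C(=O)C=C(C)[C@H]3[C@@]41C
F3 | step 14 | ent-trione ketal, (4S,5R,10S,11S)-longipin-2-ene-1,7,9-trione 7-(ethylene ketal) | O=C1CC2(OCCO2)C(C)(C)[C@H]3[C@@H]4C(=O)C=C(C)[C@H]3[C@@]41C
F4 | step 14 | (9R)-1,9-dihydroxy diol on the (4S,5R,10S,11S) cage, 7-(ethylene ketal) | O[C@@H]1CC2(OCCO2)C(C)(C)[C@H]3[C@@H]4C(O)C=C(C)[C@H]3[C@@]41C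
F5 | step 14 | (4S,5R,9R,10S,11S)-9-hydroxylongipin-2-ene-1,7-dione 7-(ethylene ketal) | O[C@@H]1CC2(OCCO2)C(C)(C)[C@H]3[C@@H]4C(=O)C=C(C)[C@H]3[C@@]41C
F6 | step 9 | 8-(hydroxymethyl)-8,11,11-trimethyl-1,4-dioxaspiro[4.6]undec-9-en-7-one (racemic) | CC1(CO)C=CC(C)(C)C2(CC1=O)OCCO2
F7 | step 9 | (7,7-dimethoxy-8,11,11-trimethyl-1,4-dioxaspiro[4.6]undec-9-en-8-yl)methanol (racemic) | CC1(CO)C=CC(C)(C)C2(CC1(OC)OC)OCCO2
F8 | step 9 | 7,7-dimethoxy-8,11,11-trimethyl-1,4-dioxaspiro[4.6]undec-9-ene-8-carbaldehyde (racemic) | CC1(C=O)C=CC(C)(C)C2(CC1(OC)OC)OCCO2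
F9 | step 9 | p-toluenesulfonylhydrazone of F8 | Cc1ccc(cc1)S(=O)(=O)NN=CC1(C)C=CC(C)(C)C2(CC1(OC)OC)OCCO2
F10 | step 9 | 8-(diazomethyl)-7,7-dimethoxy-8,11,11-trimethyl-1,4-dioxaspiro[4.6]undec-9-ene | [N-]=[N+]=CC1(C)C=CC(C)(C)C2(CC1(OC)OC)OCCO2
F11 | step 20 | (4R,5S,9R,10R,11R)-9α-hydroxylongipin-2-ene-1,7-dione | O[C@@H]1CC(=O)C(C)(C)[C@@H]2[C@H]3C(=O)C=C(C)[C@@H]2[C@]31C
F12 | step 20 | (4R,5S,7R,9R,10R,11R)-7β,9α-dihydroxylongipin-2-en-1-one | O[C@@H]1C[C@@H](O)C(C)(C)[C@@H]2[C@H]3C(=O)C=C(C)[C@@H]2[C@]31C
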